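**Assumption:** rings are lettered A to G from the 2,4,6-trihydroxyphenoxy end, and each ring is numbered from the carbon that holds the ether oxygen coming from the preceding ring (ring A from its only ether carbon). The target has no stereogenic element, so no SMILES below carries a stereodescriptor. Catalogue compounds named as starting materials are taken to be purchasable.

## Structural features

The target is a linear heptameric phlorotannin: seven benzene rings A to G joined only by six diaryl ether oxygens, with eighteen free phenolic hydroxyls and no carbon–carbon bond between rings. Ring A is a 2,4,6-trihydroxyphenyl ether and ring G a 3,4,5-trihydroxyphenyl ether. Rings B and F are 2,6-dihydroxy-1,4-phenylene diethers with B4 and F4 doubly flanked. Rings C and E are 3,4,5-trihydroxy-1,2-phenylene diethers with ether oxygens on the neighbouring carbons C1/C6 and E1/E6, and ring D is a 4,5-dihydroxy-1,3-phenylene diether. There is no stereocentre and the ethers rotate freely, so nothing has to be controlled stereochemically. The free pyrogallol units (rings C, E, G) and the phloroglucinol-type ring A oxidise readily in air, most of all under base, so all eighteen hydroxyls are kept as methyl ethers until the last step. The real difficulty is the six C(aryl)–O bonds between rings that are all electron-rich, several at carbons flanked on both sides (A1, B4, C6, E6, F4), together with the near-identical nucleophilicity of the free ring positions in any electrophilic substitution. The key step exploits that E1 (between E2–H and E6) and F1 (between F2–H and F6–H) each carry an ether oxygen that can be read as the remnant of an ester. Putting a carbonyl carbon between the D5 oxygen and E1, and between the E6 oxygen and F1, maps ring E onto 2-hydroxy-3,4,5-trimethoxybenzoic acid and ring F onto a 4-aryloxy-3,5-dimethoxybenzoic acid, two regiochemically unambiguous benzoic acids.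

## Logic of the disconnections

**25 ⇒ 24.** The eighteen O–H groups are traced back to O–CH3 groups. The polyphenol is oxidation-sensitive and would interfere with every metal-mediated step, whereas methyl ethers are inert and fall to one reagent. The gain is a robust, chromatographable precursor. The forward step must cleave eighteen ethers completely without touching the six diaryl ethers, and the work-up must exclude air and base.

**24 ⇒ 22 + 23.** The bond from A1 to the oxygen on B1 is cut. Ring A must arrive last, because its two free positions are the most nucleophilic C–H sites of the whole assembly and would take the halogen in any earlier iodination. The gain is a hexamer phenol plus a purchasable aryl iodide that can be used in excess. The forward step is a copper coupling of a di-ortho-substituted, electron-rich iodide with an unhindered phenol.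

**22 ⇒ 20.** The B1 hydroxyl is traced back to a formyl group through an aryl formate (21). The formyl group is wanted earlier: it deactivates ring B in the iodination that makes 5, and it lets one aldehyde (3) serve two purposes. The forward step needs aryl migration in a peracid oxidation of a hexamer whose other rings are all fully etherified.

**20 ⇒ 19 + 5.** The bond from the D1 oxygen to C6 is cut. This divides the molecule at the vicinal diether ring C, with an unhindered phenol on one side and a three-step iodide on the other that can be used in excess. The forward step is a copper coupling at an iodide flanked by aryloxy and methoxy groups.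

**19 ⇒ 18.** The D1 oxygen is masked as a benzyl ether. This group is orthogonal to methyl ethers and survives acylation and zerovalent nickel. The forward step is hydrogenolysis, which no other group in 18 answers to.

**18 ⇒ 17.** Carbon monoxide is inserted, in the retrosynthetic sense, into the D5 oxygen–E1 bond and into the E6 oxygen–F1 bond. Two hindered diaryl ethers, one of them on a doubly flanked oxygen, thereby become ester bonds that form by plain acylation, and the oxygen patterns of rings E and F come from benzoic acids. The forward step must excise CO from two electron-rich, ortho-substituted aryl esters in one molecule without crossover. Both 17 and 18 were re-derived from the target ring by ring and need no correction.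

**17 ⇒ 15 + 10 (through 16).** The ester bond at the D5 oxygen is cut. This gives a ring D phenol and an EFG acid. The forward acylation must not disturb the aryl ester already present in 10.

**10 ⇒ 4 + 8 (through 9).** The ester bond at the E6 oxygen is cut. The order is chosen so that the salicylic hydroxyl of 8 is acylated before the ring E carboxyl is ever activated, which removes the self-condensation of a free salicylic acid. The forward step must acylate a flanked, hydrogen-bonded phenol.

**4 and 5 ⇒ 3; 3 ⇒ 1 + 2.** Acid 4 is the oxidation product of 3 and iodide 5 its iodination product, because the F–G and B–C pairs share one skeleton. Cutting the F4 oxygen–G1 bond (the same bond as B4 oxygen–C1) gives 1 and 2. The aldehyde oxidation level of 1 is chosen over the acid so that one coupling feeds both branches. The forward coupling must cope with a hindered, electron-poor phenol.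

**8 ⇒ 7 ⇒ 6.** The E6 hydroxyl is traced back to bromide and then to hydrogen. Both free positions of 6 are equivalent, and the carboxylate directs the copper substitution.

**15 ⇒ 14 ⇒ 13 ⇒ 11 (through 12).** The D5 hydroxyl comes from bromide, the benzyl group from benzyl bromide, and the D1 oxygen from a formyl group. Starting from the bromo aldehyde places the benzyl ether at D1 and the free hydroxyl at D5 with no protecting-group exchange, which a hydroxy aldehyde start would need.

## Other disconnections considered

**Alternative 1:** The cut is the E1–E2 bond, and with it the whole of ring E, which would be grown from a four-membered ring. Thermolysis of the racemic cyclobutenone A2 would open it to a dienylketene, close E1–E2 by 6π electrocyclisation and tautomerise to the EFG phenol A1.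
- In favour: all five oxygens of ring E are placed before the ring exists, so no regiochemical question arises. The crowded E6 oxygen–F1 ether would come from addition–elimination on a squaric ester, not from an aryl C–O coupling. The key step needs no metal and belongs to a well-established reaction type for highly oxygenated phenols. The free E1 hydroxyl emerges exactly where ring D has to be attached.
- Against: the organometallic addition that leads to A2 must choose the carbonyl vinylogous to the aryloxy group and must not expel the aryloxide. Several steps are cryogenic. The D5 oxygen–E1 ether would still need a copper coupling of the flanked phenol A1, for example with 14 to reach 18.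
- Comparison: on structure, the alternative fixes the oxygen pattern by construction, which equals the chosen plan in outcome. On mechanism, its key step is better precedented than the double decarbonylation. On step economy the two are about equal (roughly nine operations to 18 against ten). The alternative solves one of the two hindered ethers of ring E, whereas the chosen step solves both at once from purchasable oxygen patterns.

**Alternative 2:** The cut is the three C–O bonds of the central hydroxyls at C4, E4 and G4, each traced back to a formyl group. A peracid Baeyer–Villiger oxidation (Dakin type) of the heptamer trialdehyde A3, followed by methanolysis of the three formates, would give the triol A4.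
- In favour: 2,6-dimethoxybenzaldehydes are among the best substrates for this oxidation, and the reaction type is fully established. A formyl group para to C1, E1 and G1 would allow three of the six ethers to be made by SNAr on para-fluorobenzaldehyde building blocks without metal. A4 needs no re-methylation, because global demethylation follows.
- Against: this is a functional-group interchange at the very end and forms no inter-ring bond. The vicinal ethers at C6 and E6, which are the real problem, sit meta to the formyl groups and gain nothing. Three aldehydes must survive every coupling. The liberated 2,6-dimethoxyphenols and the electron-rich ring A are exposed to over-oxidation by excess peracid.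
- Comparison: on the risk of the key step itself the alternative is the better. On step economy it is equal or slightly shorter if the SNAr reactions work. On strategic gain it is weaker, since the chosen plan uses the same oxidation only in a supporting role (steps 7 and 14) and reserves its key step for two of the hardest ether bonds.

**Alternative 3:** The cut is both ether bonds of ring B (oxygen to B1 and B4 to oxygen). On the complex A5, [CpRu(η6-arene)]PF6 with 2,5-dichloro-1,3-dimethoxybenzene as the arene, the phenoxide of A6 would displace the unhindered chloride and the phenoxide of A7 the flanked one. Irradiation in acetonitrile would then release the ABC trimer A8 and the complex A9.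
- In favour: the ruthenium fragment turns the electron-rich ring B into an SNAr electrophile near room temperature. Both hindered junctions (the oxygen of the hindered phenol A6 and the flanked carbon B4) would form without copper. The order of substitution is set by sterics, and A9 can be recycled.
- Against: ruthenium is stoichiometric, and complexation, two substitutions and decomplexation are spent on one ring. The second substitution joins a flanked chloride to a phenoxide with an ortho benzyloxy group. A8 ends in a benzyl ether on the C6 oxygen, so hydrogenolysis gives a phenol of the same polarity as 19. The halves could then be joined only by turning 19 into an electrophile, or by making ring D a halide, which would not survive zerovalent nickel in step 11.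
- Comparison: on mildness of C–O bond formation around ring B the alternative is better than the copper couplings of steps 1 and 15. On fit with the chosen key step and on step economy it is worse. It addresses the ABC half only, so it complements the chosen disconnection of rings E and F and does not compete with it.

Key step: step 11

## Route

Step 1
Reactants: 1 syringaldehyde (4-hydroxy-3,5-dimethoxybenzaldehyde); 2 5-bromo-1,2,3-trimethoxybenzene
Product: 3 3,5-dimethoxy-4-(3,4,5-trimethoxyphenoxy)benzaldehyde
Conditions: CuI (10 mol%), picolinic acid (20 mol%), K3PO4, DMSO, 100 °C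
Reagents that add atoms: none
Why: Ullmann diaryl ether coupling; picolinate-ligated monovalent copper is suited to 2,6-disubstituted phenols and the unhindered bromide 2 is the easy partner. The formyl group is inert to K3PO4 in DMSO and is used twice later (oxidation to 4, ring deactivation in step 3).

Step 2
Reactants: 3 3,5-dimethoxy-4-(3,4,5-trimethoxyphenoxy)benzaldehyde
Product: 4 3,5-dimethoxy-4-(3,4,5-trimethoxyphenoxy)benzoic acid (FG acid)
Conditions: NaClO2, NaH2PO4, 2-methyl-2-butene, t-BuOH/H2O, rt
Reagents that add atoms: sodium chlorite, [Na+].[O-]Cl=O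
Why: Pinnick oxidation; chlorous acid attacks only the aldehyde, and the alkene removes HOCl before it can chlorinate the trimethoxyphenoxy ring.

Step 3
Reactants: 3 3,5-dimethoxy-4-(3,4,5-trimethoxyphenoxy)benzaldehyde
Product: 5 4-(2-iodo-3,4,5-trimethoxyphenoxy)-3,5-dimethoxybenzaldehyde (BC iodide)
Conditions: NIS (1.05 equiv), TFA (cat.), MeCN, 0 °C → rt, dark
Reagents that add atoms: N-iodosuccinimide, O=C1CCC(=O)N1I
Why: Electrophilic aromatic iodination; the formyl group deactivates the benzaldehyde ring, so iodine enters the trimethoxyphenoxy ring, whose two free positions are equivalent. One equivalent of NIS should therefore give a single mono-iodide, which is the C6 halide of ring C.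

Step 4
Reactants: 6 3,4,5-trimethoxybenzoic acid
Product: 7 2-bromo-3,4,5-trimethoxybenzoic acid
Conditions: Br2, CHCl3, reflux
Reagents that add atoms: bromine, BrBr
Why: Electrophilic aromatic bromination; the two free positions of 6 are equivalent and activated by ortho and para methoxy groups, so only the 2-bromo acid can form.

Step 5
Reactants: 7 2-bromo-3,4,5-trimethoxybenzoic acid
Product: 8 2-hydroxy-3,4,5-trimethoxybenzoic acid
Conditions: CuSO4 (10 mol%), pyridine, aq. NaOH, reflux; then aq. HCl
Reagents that add atoms: sodium hydroxide, [Na+].[OH-]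
Why: Copper-catalysed hydroxylation of an ortho-halobenzoic acid (Hurtley-type substitution); the neighbouring carboxylate delivers copper to the C–Br bond, which is why hydroxide substitutes this electron-rich ring in water.

Step 6
Reactants: 4 3,5-dimethoxy-4-(3,4,5-trimethoxyphenoxy)benzoic acid; 8 2-hydroxy-3,4,5-trimethoxybenzoic acid
Product: 10 2-{[3,5-dimethoxy-4-(3,4,5-trimethoxyphenoxy)benzoyl]oxy}-3,4,5-trimethoxybenzoic acid (EFG acid), via acid chloride 9 (not isolated)
Conditions: (COCl)2, DMF (cat.), CH2Cl2, 0 °C → rt, evaporate; then 8, pyridine, DMAP (cat.), CH2Cl2, 0 °C → rt; aq. HCl work-up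
Reagents that add atoms: none
Why: O-Aroylation of a salicylic acid, the reaction type by which O-acylsalicylic acids are made; any mixed anhydride formed at the carboxylate passes the aroyl group to the neighbouring phenol through a six-membered transition state. Acylating this hydroxyl before the ring E carboxyl is activated removes the self-condensation that a free salicylic acid would undergo in step 10.

Step 7
Reactants: 11 3-bromo-4,5-dimethoxybenzaldehyde
Product: 13 3-bromo-4,5-dimethoxyphenol, via aryl formate 12 (not isolated)
Conditions: mCPBA, CH2Cl2, rt; aq. NaHCO3 wash; then K2CO3 (cat.), MeOH, 0 °C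
Reagents that add atoms: mCPBA, OOC(=O)c1cccc(Cl)c1
Why: Dakin-type Baeyer–Villiger oxidation; the para methoxy group makes the aryl group migrate in preference to hydride, and the aryl formate is cleaved by methanol under conditions that leave the aryl bromide untouched.

Step 8
Reactants: 13 3-bromo-4,5-dimethoxyphenol
Product: 14 1-(benzyloxy)-3-bromo-4,5-dimethoxybenzene
Conditions: BnBr, K2CO3, DMF, rt
Reagents that add atoms: benzyl bromide, BrCc1ccccc1
Why: Williamson ether synthesis on the only phenol; benzyl is chosen because it survives hydroxide, acylation and zerovalent nickel and is later removed by hydrogenolysis without touching methyl or diaryl ethers.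

Step 9
Reactants: 14 1-(benzyloxy)-3-bromo-4,5-dimethoxybenzene
Product: 15 5-(benzyloxy)-2,3-dimethoxyphenol
Conditions: Pd2(dba)3 (2 mol%), tBuXPhos (8 mol%), KOH, 1,4-dioxane/H2O, 100 °C; then aq. HCl
Reagents that add atoms: potassium hydroxide, [K+].[OH-]
Why: Palladium-catalysed hydroxylation of an aryl bromide with hydroxide; the bulky biarylphosphine promotes C–O reductive elimination from the arylpalladium hydroxide and suppresses diaryl ether formation. The free hydroxyl is thereby placed at D5 and the benzyl ether at D1.

Step 10
Reactants: 10 2-{[3,5-dimethoxy-4-(3,4,5-trimethoxyphenoxy)benzoyl]oxy}-3,4,5-trimethoxybenzoic acid; 15 5-(benzyloxy)-2,3-dimethoxyphenol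
Product: 17 5-(benzyloxy)-2,3-dimethoxyphenyl 2-{[3,5-dimethoxy-4-(3,4,5-trimethoxyphenoxy)benzoyl]oxy}-3,4,5-trimethoxybenzoate (depside), via acid chloride 16 (not isolated)
Conditions: (COCl)2, DMF (cat.), CH2Cl2, 0 °C → rt, evaporate; then 15, Et3N, DMAP (cat.), CH2Cl2, 0 °C → rt
Reagents that add atoms: none
Why: Esterification of a phenol with an O-acylsalicyloyl chloride, a long-used acylation; transfer from the acylpyridinium ion is much faster than attack of the phenol on the aryl ester already present, so both ester groups keep their places.

Step 11
Reactants: 17 depside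
Product: 18 5-(benzyloxy)-1-{2-[3,5-dimethoxy-4-(3,4,5-trimethoxyphenoxy)phenoxy]-3,4,5-trimethoxyphenoxy}-2,3-dimethoxybenzene (DEFG tetramer benzyl ether)
Conditions: Ni(cod)2 (20 mol%), dcypt (40 mol%), K3PO4, mesitylene, 160 °C, slow argon sweep through a reflux condenser
Reagents that add atoms: none
Why: Proposed new method: zerovalent nickel bound to the chelating diphosphine dcypt should add oxidatively to the C(acyl)–O bond of each aryl ester (D5 oxygen–CO–E1 and E6 oxygen–CO–F1) to give acylnickel aryloxides, which lose CO by de-insertion and then close the oxygen–E1 and oxygen–F1 bonds by C(aryl)–O reductive elimination. The closest known reaction type is the decarbonylative diaryl ether synthesis from a single aryl (hetero)aroate with Ni(cod)2 or Pd(OAc)2 and dcypt; doing it twice in one molecule on electron-rich benzoates with ortho or para oxygen substituents is not established, hence the label. No ring is closed and no stereocentre is formed. The step needs insertion into the two acyl C–O bonds and not into aryl–OMe, aryl–O(ester) or benzyl–O bonds; the acyl C–O bond is the weakest and most electrophilic C–O bond present, and 17 carries no halide, free hydroxyl or other carbonyl group. It needs CO loss to outrun reductive elimination back to the ester, which the bulky, electron-rich, tightly chelating diphosphine and removal of CO in the argon stream should favour. It also needs each aryloxide to stay on the nickel that cleaved it, which a non-polar solvent and moderate dilution should help. Because the contraction keeps the oxygen of each phenol component, every oxygen position in 18 is fixed by 15, 8 and 4.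

Step 12
Reactants: 18 DEFG tetramer benzyl ether
Product: 19 3-{2-[3,5-dimethoxy-4-(3,4,5-trimethoxyphenoxy)phenoxy]-3,4,5-trimethoxyphenoxy}-4,5-dimethoxyphenol (DEFG phenol)
Conditions: H2 (1 atm), 10% Pd/C, EtOAc/MeOH, rt
Reagents that add atoms: none
Why: Hydrogenolysis of a benzyl aryl ether; 18 has no other reducible group, and methyl and diaryl ethers are inert.

Step 13
Reactants: 19 DEFG phenol; 5 4-(2-iodo-3,4,5-trimethoxyphenoxy)-3,5-dimethoxybenzaldehyde
Product: 20 BCDEFG hexamer aldehyde (formyl group on B1, ring C joined through C6 to the D1 oxygen, all hydroxyls as methyl ethers)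
Conditions: CuI (20 mol%), picolinic acid (40 mol%), K3PO4, DMSO, 90 °C, 5 in excess
Reagents that add atoms: none
Why: Ullmann diaryl ether coupling of an unhindered phenol with a di-ortho-oxygenated aryl iodide, the case the picolinic acid/CuI system is suited to. The three-step iodide 5 is used in excess, and its aldehyde, on the other ring, is inert to phosphate base.

Step 14
Reactants: 20 BCDEFG hexamer aldehyde
Product: 22 BCDEFG hexamer phenol (free hydroxyl on B1), via hexamer formate 21 (not isolated)
Conditions: mCPBA (1.2 equiv), CH2Cl2, 0 °C → rt; aq. NaHCO3 wash; then K2CO3 (cat.), MeOH, 0 °C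
Reagents that add atoms: mCPBA, OOC(=O)c1cccc(Cl)c1
Why: Dakin-type Baeyer–Villiger oxidation; the 4-aryloxy-3,5-dimethoxyphenyl group migrates readily, and a small excess of peracid followed by mild methanolysis should leave the five other, fully etherified rings unchanged.

Step 15
Reactants: 22 BCDEFG hexamer phenol; 23 2-iodo-1,3,5-trimethoxybenzene
Product: 24 octadeca-O-methyl ether of the target (permethylated heptamer)
Conditions: CuI (20 mol%), picolinic acid (40 mol%), K3PO4, DMSO, 100 °C, 23 in excess
Reagents that add atoms: none
Why: Ullmann diaryl ether coupling of an unhindered phenol with a 2,6-dimethoxyaryl iodide, the pattern by which phloroglucinol-derived aryl ethers are usually made. Ring A is added last so that its very nucleophilic free positions never meet an electrophilic halogenating agent.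

Step 16
Reactants: 24 permethylated heptamer
Product: 25 target CNP0130704.0
Conditions: BBr3 (excess), CH2Cl2, −78 °C → rt, argon; then degassed MeOH/H2O; reversed-phase chromatography under argon
Reagents that add atoms: none
Why: Lewis acid cleavage of aryl methyl ethers; bromide attacks the methyl carbon of each boron-bound ether, and diaryl ethers have no sp3 carbon to attack and stay intact. Air- and base-free work-up protects the pyrogallol and phloroglucinol units.

## Compound list

1 | syringaldehyde (4-hydroxy-3,5-dimethoxybenzaldehyde) | COc1cc(C=O)cc(OC)c1O | starting material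
2 | 5-bromo-1,2,3-trimethoxybenzene | COc1cc(Br)cc(OC)c1OC | starting material
3 | 3,5-dimethoxy-4-(3,4,5-trimethoxyphenoxy)benzaldehyde | COc1cc(C=O)cc(OC)c1Oc1cc(OC)c(OC)c(OC)c1 | intermediate
4 | 3,5-dimethoxy-4-(3,4,5-trimethoxyphenoxy)benzoic acid (FG acid) | COc1cc(C(=O)O)cc(OC)c1Oc1cc(OC)c(OC)c(OC)c1 | intermediate
5 | 4-(2-iodo-3,4,5-trimethoxyphenoxy)-3,5-dimethoxybenzaldehyde (BC iodide) | COc1cc(C=O)cc(OC)c1Oc1cc(OC)c(OC)c(OC)c1I | intermediate
6 | 3,4,5-trimethoxybenzoic acid | COc1cc(C(=O)O)cc(OC)c1OC | starting material
7 | 2-bromo-3,4,5-trimethoxybenzoic acid | COc1cc(C(=O)O)c(Br)c(OC)c1OC | intermediate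
8 | 2-hydroxy-3,4,5-trimethoxybenzoic acid | COc1cc(C(=O)O)c(O)c(OC)c1OC | intermediate
9 | 3,5-dimethoxy-4-(3,4,5-trimethoxyphenoxy)benzoyl chloride | COc1cc(C(=O)Cl)cc(OC)c1Oc1cc(OC)c(OC)c(OC)c1 | intermediate
10 | 2-{[3,5-dimethoxy-4-(3,4,5-trimethoxyphenoxy)benzoyl]oxy}-3,4,5-trimethoxybenzoic acid (EFG acid) | COc1cc(C(=O)O)c(OC(=O)c2cc(OC)c(Oc3cc(OC)c(OC)c(OC)c3)c(OC)c2)c(OC)c1OC | intermediate
11 | 3-bromo-4,5-dimethoxybenzaldehyde | COc1cc(C=O)cc(Br)c1OC | starting material
12 | 3-bromo-4,5-dimethoxyphenyl formate | COc1cc(OC=O)cc(Br)c1OC | intermediate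
13 | 3-bromo-4,5-dimethoxyphenol | COc1cc(O)cc(Br)c1OC | intermediate
14 | 1-(benzyloxy)-3-bromo-4,5-dimethoxybenzene | COc1cc(OCc2ccccc2)cc(Br)c1OC | intermediate
15 | 5-(benzyloxy)-2,3-dimethoxyphenol | COc1cc(OCc2ccccc2)cc(O)c1OC | intermediate
16 | 2-{[3,5-dimethoxy-4-(3,4,5-trimethoxyphenoxy)benzoyl]oxy}-3,4,5-trimethoxybenzoyl chloride | COc1cc(C(=O)Cl)c(OC(=O)c2cc(OC)c(Oc3cc(OC)c(OC)c(OC)c3)c(OC)c2)c(OC)c1OC | intermediate
17 | 5-(benzyloxy)-2,3-dimethoxyphenyl 2-{[3,5-dimethoxy-4-(3,4,5-trimethoxyphenoxy)benzoyl]oxy}-3,4,5-trimethoxybenzoate (depside) | c1ccccc1COc1cc(OC)c(OC)c(OC(=O)c2cc(OC)c(OC)c(OC)c2OC(=O)c2cc(OC)c(Oc3cc(OC)c(OC)c(OC)c3)c(OC)c2)c1 | intermediate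
18 | DEFG tetramer benzyl ether | c1ccccc1COc1cc(OC)c(OC)c(Oc2cc(OC)c(OC)c(OC)c2Oc2cc(OC)c(Oc3cc(OC)c(OC)c(OC)c3)c(OC)c2)c1 | intermediate
19 | DEFG phenol (free hydroxyl on D1) | Oc1cc(OC)c(OC)c(Oc2cc(OC)c(OC)c(OC)c2Oc2cc(OC)c(Oc3cc(OC)c(OC)c(OC)c3)c(OC)c2)c1 | intermediate
20 | BCDEFG hexamer aldehyde (formyl on B1) | O=Cc1cc(OC)c(Oc2cc(OC)c(OC)c(OC)c2Oc2cc(OC)c(OC)c(Oc3cc(OC)c(OC)c(OC)c3Oc3cc(OC)c(Oc4cc(OC)c(OC)c(OC)c4)c(OC)c3)c2)c(OC)c1 | intermediate
21 | BCDEFG hexamer formate (formyloxy on B1) | O=COc1cc(OC)c(Oc2cc(OC)c(OC)c(OC)c2Oc2cc(OC)c(OC)c(Oc3cc(OC)c(OC)c(OC)c3Oc3cc(OC)c(Oc4cc(OC)c(OC)c(OC)c4)c(OC)c3)c2)c(OC)c1 | intermediate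
22 | BCDEFG hexamer phenol (free hydroxyl on B1) | Oc1cc(OC)c(Oc2cc(OC)c(OC)c(OC)c2Oc2cc(OC)c(OC)c(Oc3cc(OC)c(OC)c(OC)c3Oc3cc(OC)c(Oc4cc(OC)c(OC)c(OC)c4)c(OC)c3)c2)c(OC)c1 | intermediate
23 | 2-iodo-1,3,5-trimethoxybenzene | COc1cc(OC)c(I)c(OC)c1 | starting material
24 | octadeca-O-methyl ether of the target (permethylated heptamer) | COc1cc(OC)c(Oc2cc(OC)c(Oc3cc(OC)c(OC)c(OC)c3Oc3cc(OC)c(OC)c(Oc4cc(OC)c(OC)c(OC)c4Oc4cc(OC)c(Oc5cc(OC)c(OC)c(OC)c5)c(OC)c4)c3)c(OC)c2)c(OC)c1 | intermediate
25 | CNP0130704.0 (heptamer with eighteen free hydroxyls) | Oc1cc(O)c(Oc2cc(O)c(Oc3cc(O)c(O)c(O)c3Oc3cc(O)c(O)c(Oc4cc(O)c(O)c(O)c4Oc4cc(O)c(Oc5cc(O)c(O)c(O)c5)c(O)c4)c3)c(O)c2)c(O)c1 | target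

## Step count and least certain steps

Total: 16 steps. Longest linear sequence: 10 steps (for example steps 7, 8, 9, 10, 11, 12, 13, 14, 15, 16, from 11 to 25). The branches from 1 and from 6 are equally long.

**Step 11 (key step, proposed new method).** Three things may go wrong. Oxidative addition to the electron-rich benzoates may be slow, or CO may not leave before reductive elimination, so that the depside is recovered. Exchange of aryloxide ligands between nickel centres, or phosphate-mediated transesterification, may scramble the aryl and aryloxy partners before the ethers form. Carbon monoxide that is not swept out may tie up the nickel as carbonyl complexes, so that only one ester reacts.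

The fallback uses known chemistry only, sets out from 3 and 14 and returns at 18. Dakin oxidation of 3 (mCPBA, CH2Cl2; then K2CO3, MeOH) would give, through 3,5-dimethoxy-4-(3,4,5-trimethoxyphenoxy)phenyl formate F1, 3,5-dimethoxy-4-(3,4,5-trimethoxyphenoxy)phenol F2. Ullmann coupling of F2 with commercial 2-bromo-3,4,5-trimethoxybenzaldehyde (CuI, picolinic acid, K3PO4, DMSO; the ortho formyl group activates the bromide) would give the EFG aldehyde F3. A second Dakin oxidation would lead through the EFG formate F4 to the EFG phenol F5, and Ullmann coupling of F5 with bromide 14 would give 18.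

**Step 13.** Oxidative addition at the iodide flanked by aryloxy and methoxy groups may be slower than hydrodeiodination, so that 19 is recovered and 5 is consumed.

The fallback sets out from 19 and returns at 20, and replaces the deactivated iodide by two formyl-activated bromides. Ullmann coupling of 19 with 2-bromo-3,4,5-trimethoxybenzaldehyde would give the CDEFG pentamer aldehyde F6. Dakin oxidation would lead through the pentamer formate F7 to the CDEFG pentamer phenol F8. Coupling of F8 with commercial 4-bromo-3,5-dimethoxybenzaldehyde, whose bromide is activated by the para formyl group, would give 20.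

**Step 15.** Reductive dehalogenation of the very electron-rich, doubly ortho-substituted iodide 23 may outrun C–O bond formation, and the large phenoxide may dissolve poorly.

The fallback sets out from 22 and returns at 25. Coupling of 22 with 4-bromo-3,5-dimethoxybenzaldehyde (CuI, picolinic acid, K3PO4, DMSO) would give the heptamer aldehyde F9, with ring A as a 4-formyl-2,6-dimethoxyphenyl group. Dakin oxidation would lead through the heptamer formate F10 to the heptamer phenol F11, with a free hydroxyl on A4. BBr3 would then cleave the seventeen methyl ethers of F11 to give 25 directly, without 24.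

**Step 16.** Cleavage of eighteen ethers may stop short at some of them, and the polyphenol may degrade oxidatively during isolation, which would give mixtures that are hard to separate on a polar stationary phase.

The fallback sets out from 24 and returns at 25, and changes the isolation. The crude product of the BBr3 reaction would be acetylated (Ac2O, pyridine) to the octadecaacetate F12, which is stable in air and separable on silica from incompletely cleaved material. Acid-catalysed methanolysis (AcCl (cat.), MeOH, argon) would then release 25 without base.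

**Step 1.** The phenoxide of 1 is hindered and made less nucleophilic by the para formyl group, so conversion in the copper coupling may be low.

The fallback sets out from 1 and returns at 3. Chan–Lam coupling of 1 with (3,4,5-trimethoxyphenyl)boronic acid (Cu(OAc)2, pyridine, 4 Å molecular sieves, CH2Cl2, air, rt) uses divalent copper and an aryl nucleophile in place of the bromide 2. It makes no new compound (F0).

## Further compounds

F1 | step 11 | 3,5-dimethoxy-4-(3,4,5-trimethoxyphenoxy)phenyl formate | O=COc1cc(OC)c(Oc2cc(OC)c(OC)c(OC)c2)c(OC)c1
F2 | step 11 | 3,5-dimethoxy-4-(3,4,5-trimethoxyphenoxy)phenol | Oc1cc(OC)c(Oc2cc(OC)c(OC)c(OC)c2)c(OC)c1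
F3 | step 11 | EFG aldehyde, 2-[3,5-dimethoxy-4-(3,4,5-trimethoxyphenoxy)phenoxy]-3,4,5-trimethoxybenzaldehyde | O=Cc1cc(OC)c(OC)c(OC)c1Oc1cc(OC)c(Oc2cc(OC)c(OC)c(OC)c2)c(OC)c1
F4 | step 11 | EFG formate, 2-[3,5-dimethoxy-4-(3,4,5-trimethoxyphenoxy)phenoxy]-3,4,5-trimethoxyphenyl formate | O=COc1cc(OC)c(OC)c(OC)c1Oc1cc(OC)c(Oc2cc(OC)c(OC)c(OC)c2)c(OC)c1
F5 | step 11 | EFG phenol, 2-[3,5-dimethoxy-4-(3,4,5-trimethoxyphenoxy)phenoxy]-3,4,5-trimethoxyphenol | Oc1cc(OC)c(OC)c(OC)c1Oc1cc(OC)c(Oc2cc(OC)c(OC)c(OC)c2)c(OC)c1
F6 | step 13 | CDEFG pentamer aldehyde (formyl on C1) | O=Cc1cc(OC)c(OC)c(OC)c1Oc1cc(OC)c(OC)c(Oc2cc(OC)c(OC)c(OC)c2Oc2cc(OC)c(Oc3cc(OC)c(OC)c(OC)c3)c(OC)c2)c1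
F7 | step 13 | CDEFG pentamer formate (formyloxy on C1) | O=COc1cc(OC)c(OC)c(OC)c1Oc1cc(OC)c(OC)c(Oc2cc(OC)c(OC)c(OC)c2Oc2cc(OC)c(Oc3cc(OC)c(OC)c(OC)c3)c(OC)c2)c1
F8 | step 13 | CDEFG pentamer phenol (free hydroxyl on C1) | Oc1cc(OC)c(OC)c(OC)c1Oc1cc(OC)c(OC)c(Oc2cc(OC)c(OC)c(OC)c2Oc2cc(OC)c(Oc3cc(OC)c(OC)c(OC)c3)c(OC)c2)c1
F9 | step 15 | heptamer aldehyde (formyl on A4, seventeen methyl ethers) | O=Cc1cc(OC)c(Oc2cc(OC)c(Oc3cc(OC)c(OC)c(OC)c3Oc3cc(OC)c(OC)c(Oc4cc(OC)c(OC)c(OC)c4Oc4cc(OC)c(Oc5cc(OC)c(OC)c(OC)c5)c(OC)c4)c3)c(OC)c2)c(OC)c1
F10 | step 15 | heptamer formate (formyloxy on A4) | O=COc1cc(OC)c(Oc2cc(OC)c(Oc3cc(OC)c(OC)c(OC)c3Oc3cc(OC)c(OC)c(Oc4cc(OC)c(OC)c(OC)c4Oc4cc(OC)c(Oc5cc(OC)c(OC)c(OC)c5)c(OC)c4)c3)c(OC)c2)c(OC)c1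
F11 | step 15 | heptamer phenol (free hydroxyl on A4, seventeen methyl ethers) | Oc1cc(OC)c(Oc2cc(OC)c(Oc3cc(OC)c(OC)c(OC)c3Oc3cc(OC)c(OC)c(Oc4cc(OC)c(OC)c(OC)c4Oc4cc(OC)c(Oc5cc(OC)c(OC)c(OC)c5)c(OC)c4)c3)c(OC)c2)c(OC)c1
F12 | step 16 | octadecaacetate of 25 | CC(=O)Oc1cc(OC(C)=O)c(Oc2cc(OC(C)=O)c(Oc3cc(OC(C)=O)c(OC(C)=O)c(OC(C)=O)c3Oc3cc(OC(C)=O)c(OC(C)=O)c(Oc4cc(OC(C)=O)c(OC(C)=O)c(OC(C)=O)c4Oc4cc(OC(C)=O)c(Oc5cc(OC(C)=O)c(OC(C)=O)c(OC(C)=O)c5)c(OC(C)=O)c4)c3)c(OC(C)=O)c2)c(OC(C)=O)c1
F0 | step 1 | none | none
A1 | alternative 1 | EFG phenol, 2-[3,5-dimethoxy-4-(3,4,5-trimethoxyphenoxy)phenoxy]-3,4,5-trimethoxyphenol | Oc1cc(OC)c(OC)c(OC)c1Oc1cc(OC)c(Oc2cc(OC)c(OC)c(OC)c2)c(OC)c1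
A2 | alternative 1 | 2-[3,5-dimethoxy-4-(3,4,5-trimethoxyphenoxy)phenoxy]-3,4-dimethoxy-4-(1-methoxyethenyl)cyclobut-2-en-1-one (racemic) | C=C(OC)C1(OC)C(OC)=C(Oc2cc(OC)c(Oc3cc(OC)c(OC)c(OC)c3)c(OC)c2)C1=O
A3 | alternative 2 | heptamer trialdehyde (formyl on C4, E4 and G4, otherwise methylated) | COc1cc(OC)c(Oc2cc(OC)c(Oc3cc(OC)c(C=O)c(OC)c3Oc3cc(OC)c(OC)c(Oc4cc(OC)c(C=O)c(OC)c4Oc4cc(OC)c(Oc5cc(OC)c(C=O)c(OC)c5)c(OC)c4)c3)c(OC)c2)c(OC)c1
A4 | alternative 2 | heptamer triol (free hydroxyls on C4, E4 and G4, otherwise methylated) | COc1cc(OC)c(Oc2cc(OC)c(Oc3cc(OC)c(O)c(OC)c3Oc3cc(OC)c(OC)c(Oc4cc(OC)c(O)c(OC)c4Oc4cc(OC)c(Oc5cc(OC)c(O)c(OC)c5)c(OC)c4)c3)c(OC)c2)c(OC)c1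
A5 | alternative 3 | [CpRu(η6-2,5-dichloro-1,3-dimethoxybenzene)]PF6 | COc1cc(Cl)cc(OC)c1Cl.[CH-]1C=CC=C1.[Ru+2].F[P-](F)(F)(F)(F)F
A6 | alternative 3 | 2,4,6-trimethoxyphenol | COc1cc(OC)c(O)c(OC)c1
A7 | alternative 3 | 2-(benzyloxy)-3,4,5-trimethoxyphenol | COc1cc(O)c(OCc2ccccc2)c(OC)c1OC
A8 | alternative 3 | ABC trimer, permethylated, benzyl ether on the C6 oxygen | COc1cc(OC)c(Oc2cc(OC)c(Oc3cc(OC)c(OC)c(OC)c3OCc3ccccc3)c(OC)c2)c(OC)c1
A9 | alternative 3 | [CpRu(MeCN)3]PF6 | CC#N.CC#N.CC#N.[CH-]1C=CC=C1.[Ru+2].F[P-](F)(F)(F)(F)F
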